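**Strategy.** The plan disconnects ring B at C9–C10 and ring A at C4–C5 (labdane numbering), leading back to an open-chain epoxy-ene. It exploits that C9, the spiro carbon shared by ring B and the oxolane, carries the ether oxygen and adjoins oxygenated C8: C9 can therefore be the nucleophilic carbon of an enol silyl ether of a C8 ketone. A silyl triflate triggered cation–olefin bicyclisation, mirroring the ring B closure of labdane biosynthesis, forms rings A and B and sets C4, C5, C10 and C9 in one operation from a bought epoxide stereocentre. Its precursor is an (E)-2-(silyloxyalkylidene)oxolane bearing C13 preset and a 2,2-disubstituted oxirane.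

Key step: step 15

Remark: atom numbers are those of the labdane skeleton (ring A = C1–C5/C10, ring B = C5–C10); α/β refer to the usual drawing in which the C10 methyl group (C20) is β.

**Route**

Step 1
Reactants: 1 2-bromoprop-2-en-1-ol; 2 ethynyl[tri(propan-2-yl)]silane
Product: 3 2-methylidene-4-[tri(propan-2-yl)silyl]but-3-yn-1-ol
Conditions: PdCl2(PPh3)2 (cat.), CuI (cat.), Et3N, THF, rt
Reagents that add atoms: none
Why: Sonogashira coupling of the vinyl bromide with the terminal alkyne should tolerate the free allylic alcohol and creates no stereocentre.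

Step 2
Reactants: 3 2-methylidene-4-[tri(propan-2-yl)silyl]but-3-yn-1-ol
Product: 4 [(2R)-2-{[tri(propan-2-yl)silyl]ethynyl}oxiran-2-yl]methanol
Conditions: Ti(OiPr)4 (cat.), D-(−)-diisopropyl tartrate (cat.), t-BuOOH, 4 Å molecular sieves, CH2Cl2, −20 °C
Reagents that add atoms: tert-butyl hydroperoxide, CC(C)(C)OO
Why: Sharpless–Katsuki asymmetric epoxidation of the 2-substituted allylic alcohol sets the future C13, the D-(−)-tartrate delivering oxygen to the face that gives the (R)-epoxy alcohol (the sense in which it turns allyl alcohol into (R)-glycidol).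

Step 3
Reactants: 4 [(2R)-2-{[tri(propan-2-yl)silyl]ethynyl}oxiran-2-yl]methanol
Product: 5 tert-butyl(dimethyl){[(2S)-2-{[tri(propan-2-yl)silyl]ethynyl}oxiran-2-yl]methoxy}silane
Conditions: TBSCl, imidazole, DMF, 0 °C → rt
Reagents that add atoms: tert-butyl(chloro)dimethylsilane, CC(C)(C)[Si](C)(C)Cl
Why: Silylation of the primary alcohol blocks Payne rearrangement in the next step; the stereocentre is untouched and its descriptor changes only through the priority rules.

Step 4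
Reactants: 5 tert-butyl(dimethyl){[(2S)-2-{[tri(propan-2-yl)silyl]ethynyl}oxiran-2-yl]methoxy}silane; 6 lithium acetylide ethylenediamine complex
Product: 7 (2R)-1-{[tert-butyl(dimethyl)silyl]oxy}-2-{[tri(propan-2-yl)silyl]ethynyl}pent-4-yn-2-ol
Conditions: DMSO–THF, 0 °C → rt
Reagents that add atoms: none
Why: SN2 opening of the oxirane by acetylide at the unsubstituted CH2 (the future C12) should give the tertiary homopropargylic alcohol without touching the quaternary centre.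

Step 5
Reactants: 7 (2R)-1-{[tert-butyl(dimethyl)silyl]oxy}-2-{[tri(propan-2-yl)silyl]ethynyl}pent-4-yn-2-ol
Product: 8 tert-butyl(dimethyl){[(2R)-2-{[tri(propan-2-yl)silyl]ethynyl}-2,3-dihydrofuran-2-yl]methoxy}silane
Conditions: Mo(CO)6 (cat.), Me3NO (cat.), Et3N, Et2O, rt
Reagents that add atoms: none
Why: Endo-selective alkynol cycloisomerisation through a molybdenum vinylidene should close the 2,3-dihydrofuran (O–C9 bond) from the terminal alkyne only, the silylated alkyne being inert.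

Step 6
Reactants: 8 tert-butyl(dimethyl){[(2R)-2-{[tri(propan-2-yl)silyl]ethynyl}-2,3-dihydrofuran-2-yl]methoxy}silane; 9 N-methoxy-N-methylacetamide
Product: 11 1-[(5R)-5-({[tert-butyl(dimethyl)silyl]oxy}methyl)-5-{[tri(propan-2-yl)silyl]ethynyl}-4,5-dihydrofuran-2-yl]ethan-1-one, via lithiated dihydrofuran 10 (not isolated)
Conditions: t-BuLi, THF, −78 → 0 °C; then 9, −78 °C
Reagents that add atoms: none
Why: α-Lithiation of the cyclic enol ether at the vinylic C–H next to oxygen followed by Weinreb amide acylation should give the 2-acyl-4,5-dihydrofuran (C7 and C8 installed).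

Step 7
Reactants: 12 [(2R)-2-methyloxiran-2-yl]methanol ((R)-2-methylglycidol)
Product: 13 [(2S)-2-methyloxiran-2-yl]methyl 4-methylbenzenesulfonate
Conditions: TsCl, Et3N, DMAP (cat.), CH2Cl2, 0 °C
Reagents that add atoms: 4-methylbenzenesulfonyl chloride, Cc1ccc(cc1)S(Cl)(=O)=O
Why: Sulfonylation of the primary alcohol leaves the quaternary centre untouched, the change of descriptor being a consequence of the priority rules only.

Step 8
Reactants: 13 [(2S)-2-methyloxiran-2-yl]methyl 4-methylbenzenesulfonate; 14 vinylmagnesium bromide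
Product: 16 (2S)-2-methyl-2-(prop-2-en-1-yl)oxirane, via hydroxy tosylate 15 (not isolated)
Conditions: CH2=CHMgBr, CuI (cat.), THF, −40 °C; H2O work-up; then K2CO3, MeOH, rt
Reagents that add atoms: none
Why: Copper-catalysed Grignard opening of the oxirane at its CH2 and Williamson-type closure of the alkoxide onto the tosyloxymethyl carbon transpose the epoxide while the bought stereocentre (future C4) keeps all four bonds.

Step 9
Reactants: 17 ethyl 3-oxobutanoate
Product: 18 ethyl (2E)-3-{[(trifluoromethyl)sulfonyl]oxy}but-2-enoate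
Conditions: Tf2O, (CH3)4NOH (aq), hexanes, 5 °C → rt
Reagents that add atoms: trifluoromethanesulfonic anhydride, O=S(=O)(OS(=O)(=O)C(F)(F)F)C(F)(F)F
Why: O-Triflation of the non-chelated ammonium enolate of the β-keto ester should give the (E)-enol triflate, which fixes the later C5=C10 geometry.

Step 10
Reactants: 16 (2S)-2-methyl-2-(prop-2-en-1-yl)oxirane; 18 ethyl (2E)-3-{[(trifluoromethyl)sulfonyl]oxy}but-2-enoate
Product: 20 ethyl (2E)-3-methyl-6-[(2S)-2-methyloxiran-2-yl]hex-2-enoate, via B-alkyl-9-BBN 19 (not isolated)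
Conditions: 9-BBN, THF, 0 °C → rt; then 18, PdCl2(dppf) (cat.), K3PO4 (aq), DMF, rt
Reagents that add atoms: none
Why: Anti-Markovnikov hydroboration and B-alkyl Suzuki–Miyaura coupling with retention of the enol triflate geometry should give the (E)-trisubstituted alkene with the oxirane intact.

Step 11
Reactants: 20 ethyl (2E)-3-methyl-6-[(2S)-2-methyloxiran-2-yl]hex-2-enoate
Product: 21 (2E)-3-methyl-6-[(2S)-2-methyloxiran-2-yl]hex-2-en-1-ol
Conditions: iBu2AlH, CH2Cl2, −78 °C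
Reagents that add atoms: none
Why: 1,2-Reduction of the enoate by the aluminium hydride at low temperature should give the allylic alcohol faster than any opening of the hindered oxirane.

Step 12
Reactants: 21 (2E)-3-methyl-6-[(2S)-2-methyloxiran-2-yl]hex-2-en-1-ol
Product: 23 (2S)-2-[(4E)-6-bromo-4-methylhex-4-en-1-yl]-2-methyloxirane, via allylic mesylate 22 (not isolated)
Conditions: MsCl, Et3N, CH2Cl2, −40 °C; then LiBr, THF, 0 °C
Reagents that add atoms: lithium bromide, [Li+].[Br-]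
Why: Mesylation and SN2 displacement by bromide is the standard entry to epoxy allylic bromides and keeps both the alkene geometry and the oxirane.

Step 13
Reactants: 11 1-[(5R)-5-({[tert-butyl(dimethyl)silyl]oxy}methyl)-5-{[tri(propan-2-yl)silyl]ethynyl}-4,5-dihydrofuran-2-yl]ethan-1-one; 23 (2S)-2-[(4E)-6-bromo-4-methylhex-4-en-1-yl]-2-methyloxirane
Product: 25 (4E)-1-[(5R)-5-({[tert-butyl(dimethyl)silyl]oxy}methyl)-5-{[tri(propan-2-yl)silyl]ethynyl}-4,5-dihydrofuran-2-yl]-5-methyl-8-[(2S)-2-methyloxiran-2-yl]oct-4-en-1-one, via lithium enolate 24 (not isolated)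
Conditions: LiN(iPr)2, THF, −78 °C; then 23, DMPU, −78 → −20 °C
Reagents that add atoms: none
Why: The acetyl group is the only enolisable position, so kinetic enolate formation and SN2 alkylation with the allylic bromide should forge C6–C7 and complete the carbon chain.

Step 14
Reactants: 25 (4E)-1-[(5R)-5-({[tert-butyl(dimethyl)silyl]oxy}methyl)-5-{[tri(propan-2-yl)silyl]ethynyl}-4,5-dihydrofuran-2-yl]-5-methyl-8-[(2S)-2-methyloxiran-2-yl]oct-4-en-1-one
Product: 26 tert-butyl(dimethyl){[(2R,5E)-5-{(4E)-5-methyl-8-[(2S)-2-methyloxiran-2-yl]-1-[(triethylsilyl)oxy]oct-4-en-1-ylidene}-2-{[tri(propan-2-yl)silyl]ethynyl}oxolan-2-yl]methoxy}silane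
Conditions: RhCl(PPh3)3 (cat.), Et3SiH, benzene, 60 °C
Reagents that add atoms: triethylsilane, CC[SiH](CC)CC
Why: Rhodium-catalysed 1,4-hydrosilylation of the enone through its s-cis conformer should saturate C11 (making the oxolane) and give regiospecifically the tetrasubstituted enol silyl ether with OSi cis to C11, i.e. the (E)-isomer.

Step 15
Reactants: 26 tert-butyl(dimethyl){[(2R,5E)-5-{(4E)-5-methyl-8-[(2S)-2-methyloxiran-2-yl]-1-[(triethylsilyl)oxy]oct-4-en-1-ylidene}-2-{[tri(propan-2-yl)silyl]ethynyl}oxolan-2-yl]methoxy}silane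
Product: 27 (4S,5S,9S,10S,13R)-16-{[tert-butyl(dimethyl)silyl]oxy}-9,13-epoxy-19-[(triethylsilyl)oxy]-15-[tri(propan-2-yl)silyl]-17-norlabd-14-yn-8-one
Conditions: Et3SiOTf (cat.), 2,6-di-tert-butyl-4-methylpyridine, CH2Cl2, −78 °C
Reagents that add atoms: none
Why: Et3SiOTf silylates the oxirane oxygen, the C5=C10 π bond opens the activated oxirane at C4 with inversion, the resulting tertiary C10 cation is captured by C9 of the α-alkoxy enol silyl ether (Mukaiyama-type alkylation), and the silyloxocarbenium ion at C8 returns its silyl group to triflate, so that the silyl triflate turns over and the former oxirane oxygen ends as the C19 silyl ether. The closest known reaction types are the epoxide-initiated cation–olefin polycyclisation terminated by an enol silyl ether and the Lewis acid mediated tert-alkylation of enol silanes. Ring A closes by 6-endo-trig attack of the alkene on C4 (exo opening of the oxirane) and ring B by 6-endo-trig attack of the enol ether on the C10 cation, both through chair-like arrays. C4 is fixed by the bought epoxide (inversion), C5 and C10 by anti addition across the (E)-C5=C10 bond in the chair–chair fold (trans ring fusion), and C9 by the (E)-enol ether geometry, which places the ring oxygen axial (α) and C11 equatorial (β). The step needs the oxirane CH2–O arm and not the methyl group to sit axial at C4, expected because the ring-strained CH2 is tilted away from the developing 1,3-diaxial contact with the C10 methyl group, and it needs bonding at C9 and not C8, which the polarity of the enol silane (nucleophilic carbon β to OSi) secures. The preset C13 is matched, since C10 approaches the oxolane face that carries the slim alkynyl group.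

Step 16
Reactants: 27 (4S,5S,9S,10S,13R)-16-{[tert-butyl(dimethyl)silyl]oxy}-9,13-epoxy-19-[(triethylsilyl)oxy]-15-[tri(propan-2-yl)silyl]-17-norlabd-14-yn-8-one
Product: 28 (4S,5S,9S,10S,13R)-16-{[tert-butyl(dimethyl)silyl]oxy}-9,13-epoxy-7-hydroxy-19-[(triethylsilyl)oxy]-15-[tri(propan-2-yl)silyl]-17-norlabd-6-en-14-yn-8-one
Conditions: KOtBu, O2 (1 atm), t-BuOH–THF, 0 °C → rt; then AcOH
Reagents that add atoms: dioxygen, O=O
Why: Base-mediated autoxidation of the ketone, whose only enolisable position is C7 because C9 is quaternary, should give the 7,8-diketone that rests as the diosphenol enolised towards C6.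

Step 17
Reactants: 28 (4S,5S,9S,10S,13R)-16-{[tert-butyl(dimethyl)silyl]oxy}-9,13-epoxy-7-hydroxy-19-[(triethylsilyl)oxy]-15-[tri(propan-2-yl)silyl]-17-norlabd-6-en-14-yn-8-one
Product: 29 (4S,5S,9S,10S,13R)-16-{[tert-butyl(dimethyl)silyl]oxy}-9,13-epoxy-7,19-bis[(triethylsilyl)oxy]-15-[tri(propan-2-yl)silyl]-17-norlabd-6-en-14-yn-8-one
Conditions: Et3SiCl, imidazole, DMF, 0 °C
Reagents that add atoms: chlorotriethylsilane, CC[Si](Cl)(CC)CC
Why: O-Silylation of the acidic diosphenol hydroxyl masks C7 as an enol ether and leaves C8 as the only carbonyl group (any C19 hydroxyl freed in step 16 would be silylated again here).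

Step 18
Reactants: 29 (4S,5S,9S,10S,13R)-16-{[tert-butyl(dimethyl)silyl]oxy}-9,13-epoxy-7,19-bis[(triethylsilyl)oxy]-15-[tri(propan-2-yl)silyl]-17-norlabd-6-en-14-yn-8-one
Product: 32 (4S,5S,8R,9S,10S,13R)-8-acetoxy-16-{[tert-butyl(dimethyl)silyl]oxy}-9,13-epoxy-19-[(triethylsilyl)oxy]-15-[tri(propan-2-yl)silyl]labd-14-yn-7-one, via lithium alkoxide 30 (not isolated), via enol ether acetate 31 (not isolated)
Conditions: MeLi, THF, −78 °C; then Ac2O, −78 → 0 °C; then citric acid (aq), THF, 0 °C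
Reagents that add atoms: methyllithium, [Li]C; acetic anhydride, CC(=O)OC(C)=O
Why: 1,2-Addition of methyllithium to the C8 carbonyl from the α-face, anti to the syn-axial C10 methyl group, should set C8 (8β-oxygen, 8α-methyl), the hindered tertiary alkoxide is acetylated in situ, and mild acid hydrolyses the silyl enol ether to the C7 ketone.

Step 19
Reactants: 32 (4S,5S,8R,9S,10S,13R)-8-acetoxy-16-{[tert-butyl(dimethyl)silyl]oxy}-9,13-epoxy-19-[(triethylsilyl)oxy]-15-[tri(propan-2-yl)silyl]labd-14-yn-7-one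
Product: 33 (4S,5S,8R,9S,10S,13R)-8-acetoxy-9,13-epoxy-16,19-dihydroxylabd-14-yn-7-one
Conditions: Bu4NF, AcOH, THF, 0 °C → rt
Reagents that add atoms: none
Why: Buffered fluoride should cleave both silyl ethers and the alkynyl C–Si bond while the hindered tertiary acetate next to the ketone survives.

Step 20
Reactants: 33 (4S,5S,8R,9S,10S,13R)-8-acetoxy-9,13-epoxy-16,19-dihydroxylabd-14-yn-7-one
Product: 34 (4S,5S,8R,9S,10S,13R)-8-acetoxy-9,13:15,16-diepoxy-19-hydroxylabd-14-en-7-one (CNP0239339.1)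
Conditions: Mo(CO)6 (cat.), Me3NO (cat.), Et3N, Et2O, rt
Reagents that add atoms: none
Why: Endo-selective cycloisomerisation of the C16 homopropargylic alcohol through a molybdenum vinylidene should close the acid-labile spiro 2,3-dihydrofuran last, under non-acidic conditions, the remote C19 hydroxyl having no alkyne within reach.

**Compound list**

1 | 2-bromoprop-2-en-1-ol | C=C(Br)CO | starting material
2 | ethynyl[tri(propan-2-yl)]silane | C#C[Si](C(C)C)(C(C)C)C(C)C | starting material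
3 | 2-methylidene-4-[tri(propan-2-yl)silyl]but-3-yn-1-ol | C=C(CO)C#C[Si](C(C)C)(C(C)C)C(C)C | intermediate
4 | [(2R)-2-{[tri(propan-2-yl)silyl]ethynyl}oxiran-2-yl]methanol | CC(C)[Si](C(C)C)(C(C)C)C#C[C@@]1(CO)CO1 | intermediate
5 | tert-butyl(dimethyl){[(2S)-2-{[tri(propan-2-yl)silyl]ethynyl}oxiran-2-yl]methoxy}silane | CC(C)[Si](C(C)C)(C(C)C)C#C[C@@]1(CO[Si](C)(C)C(C)(C)C)CO1 | intermediate
6 | lithium acetylide ethylenediamine complex | [Li]C#C.NCCN | starting material
7 | (2R)-1-{[tert-butyl(dimethyl)silyl]oxy}-2-{[tri(propan-2-yl)silyl]ethynyl}pent-4-yn-2-ol | C#CC[C@@](C#C[Si](C(C)C)(C(C)C)C(C)C)(CO[Si](C)(C)C(C)(C)C)O | intermediate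
8 | tert-butyl(dimethyl){[(2R)-2-{[tri(propan-2-yl)silyl]ethynyl}-2,3-dihydrofuran-2-yl]methoxy}silane | C1=CC[C@@](C#C[Si](C(C)C)(C(C)C)C(C)C)(CO[Si](C)(C)C(C)(C)C)O1 | intermediate
9 | N-methoxy-N-methylacetamide | CC(=O)N(C)OC | starting material
10 | [(5R)-5-({[tert-butyl(dimethyl)silyl]oxy}methyl)-5-{[tri(propan-2-yl)silyl]ethynyl}-4,5-dihydrofuran-2-yl]lithium | [Li]C1=CC[C@@](C#C[Si](C(C)C)(C(C)C)C(C)C)(CO[Si](C)(C)C(C)(C)C)O1 | intermediate
11 | 1-[(5R)-5-({[tert-butyl(dimethyl)silyl]oxy}methyl)-5-{[tri(propan-2-yl)silyl]ethynyl}-4,5-dihydrofuran-2-yl]ethan-1-one | CC(=O)C1=CC[C@@](C#C[Si](C(C)C)(C(C)C)C(C)C)(CO[Si](C)(C)C(C)(C)C)O1 | intermediate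
12 | [(2R)-2-methyloxiran-2-yl]methanol | C[C@@]1(CO)CO1 | starting material
13 | [(2S)-2-methyloxiran-2-yl]methyl 4-methylbenzenesulfonate | C[C@@]1(COS(=O)(=O)c2ccc(C)cc2)CO1 | intermediate
14 | vinylmagnesium bromide | C=C[Mg]Br | starting material
15 | (2S)-2-hydroxy-2-methylpent-4-en-1-yl 4-methylbenzenesulfonate | C[C@@](O)(COS(=O)(=O)c1ccc(C)cc1)CC=C | intermediate
16 | (2S)-2-methyl-2-(prop-2-en-1-yl)oxirane | C[C@@]1(CO1)CC=C | intermediate
17 | ethyl 3-oxobutanoate | CCOC(=O)CC(C)=O | starting material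
18 | ethyl (2E)-3-{[(trifluoromethyl)sulfonyl]oxy}but-2-enoate | CCOC(=O)/C=C(\C)OS(=O)(=O)C(F)(F)F | intermediate
19 | 9-{3-[(2S)-2-methyloxiran-2-yl]propyl}-9-borabicyclo[3.3.1]nonane | C[C@@]1(CO1)CCCB2C3CCCC2CCC3 | intermediate
20 | ethyl (2E)-3-methyl-6-[(2S)-2-methyloxiran-2-yl]hex-2-enoate | C[C@@]1(CO1)CCC/C(C)=C/C(=O)OCC | intermediate
21 | (2E)-3-methyl-6-[(2S)-2-methyloxiran-2-yl]hex-2-en-1-ol | C[C@@]1(CO1)CCC/C(C)=C/CO | intermediate
22 | (2E)-3-methyl-6-[(2S)-2-methyloxiran-2-yl]hex-2-en-1-yl methanesulfonate | C[C@@]1(CO1)CCC/C(C)=C/COS(C)(=O)=O | intermediate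
23 | (2S)-2-[(4E)-6-bromo-4-methylhex-4-en-1-yl]-2-methyloxirane | C[C@@]1(CO1)CCC/C(C)=C/CBr | intermediate
24 | lithium enolate of 11 (lithium 1-[(5R)-5-({[tert-butyl(dimethyl)silyl]oxy}methyl)-5-{[tri(propan-2-yl)silyl]ethynyl}-4,5-dihydrofuran-2-yl]ethen-1-olate) | [Li]OC(=C)C1=CC[C@@](C#C[Si](C(C)C)(C(C)C)C(C)C)(CO[Si](C)(C)C(C)(C)C)O1 | intermediate
25 | (4E)-1-[(5R)-5-({[tert-butyl(dimethyl)silyl]oxy}methyl)-5-{[tri(propan-2-yl)silyl]ethynyl}-4,5-dihydrofuran-2-yl]-5-methyl-8-[(2S)-2-methyloxiran-2-yl]oct-4-en-1-one | C[C@@]1(CO1)CCC/C(C)=C/CCC(=O)C2=CC[C@@](C#C[Si](C(C)C)(C(C)C)C(C)C)(CO[Si](C)(C)C(C)(C)C)O2 | intermediate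
26 | tert-butyl(dimethyl){[(2R,5E)-5-{(4E)-5-methyl-8-[(2S)-2-methyloxiran-2-yl]-1-[(triethylsilyl)oxy]oct-4-en-1-ylidene}-2-{[tri(propan-2-yl)silyl]ethynyl}oxolan-2-yl]methoxy}silane | C[C@@]1(CO1)CCC/C(C)=C/CC/C(O[Si](CC)(CC)CC)=C2/CC[C@@](C#C[Si](C(C)C)(C(C)C)C(C)C)(CO[Si](C)(C)C(C)(C)C)O2 | intermediate
27 | (4S,5S,9S,10S,13R)-16-{[tert-butyl(dimethyl)silyl]oxy}-9,13-epoxy-19-[(triethylsilyl)oxy]-15-[tri(propan-2-yl)silyl]-17-norlabd-14-yn-8-one | O=C1CC[C@H]2[C@@](C)(CO[Si](CC)(CC)CC)CCC[C@]2(C)[C@@]12CC[C@@](C#C[Si](C(C)C)(C(C)C)C(C)C)(CO[Si](C)(C)C(C)(C)C)O2 | intermediate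
28 | (4S,5S,9S,10S,13R)-16-{[tert-butyl(dimethyl)silyl]oxy}-9,13-epoxy-7-hydroxy-19-[(triethylsilyl)oxy]-15-[tri(propan-2-yl)silyl]-17-norlabd-6-en-14-yn-8-one | O=C1C(O)=C[C@H]2[C@@](C)(CO[Si](CC)(CC)CC)CCC[C@]2(C)[C@@]12CC[C@@](C#C[Si](C(C)C)(C(C)C)C(C)C)(CO[Si](C)(C)C(C)(C)C)O2 | intermediate
29 | (4S,5S,9S,10S,13R)-16-{[tert-butyl(dimethyl)silyl]oxy}-9,13-epoxy-7,19-bis[(triethylsilyl)oxy]-15-[tri(propan-2-yl)silyl]-17-norlabd-6-en-14-yn-8-one | O=C1C(O[Si](CC)(CC)CC)=C[C@H]2[C@@](C)(CO[Si](CC)(CC)CC)CCC[C@]2(C)[C@@]12CC[C@@](C#C[Si](C(C)C)(C(C)C)C(C)C)(CO[Si](C)(C)C(C)(C)C)O2 | intermediate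
30 | lithium (4S,5S,8R,9S,10S,13R)-16-{[tert-butyl(dimethyl)silyl]oxy}-9,13-epoxy-7,19-bis[(triethylsilyl)oxy]-15-[tri(propan-2-yl)silyl]labd-6-en-14-yn-8-olate | [Li]O[C@@]1(C)C(O[Si](CC)(CC)CC)=C[C@H]2[C@@](C)(CO[Si](CC)(CC)CC)CCC[C@]2(C)[C@@]12CC[C@@](C#C[Si](C(C)C)(C(C)C)C(C)C)(CO[Si](C)(C)C(C)(C)C)O2 | intermediate
31 | (4S,5S,8R,9S,10S,13R)-16-{[tert-butyl(dimethyl)silyl]oxy}-9,13-epoxy-7,19-bis[(triethylsilyl)oxy]-15-[tri(propan-2-yl)silyl]labd-6-en-14-yn-8-yl acetate | CC(=O)O[C@@]1(C)C(O[Si](CC)(CC)CC)=C[C@H]2[C@@](C)(CO[Si](CC)(CC)CC)CCC[C@]2(C)[C@@]12CC[C@@](C#C[Si](C(C)C)(C(C)C)C(C)C)(CO[Si](C)(C)C(C)(C)C)O2 | intermediate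
32 | (4S,5S,8R,9S,10S,13R)-8-acetoxy-16-{[tert-butyl(dimethyl)silyl]oxy}-9,13-epoxy-19-[(triethylsilyl)oxy]-15-[tri(propan-2-yl)silyl]labd-14-yn-7-one | CC(=O)O[C@@]1(C)C(=O)C[C@H]2[C@@](C)(CO[Si](CC)(CC)CC)CCC[C@]2(C)[C@@]12CC[C@@](C#C[Si](C(C)C)(C(C)C)C(C)C)(CO[Si](C)(C)C(C)(C)C)O2 | intermediate
33 | (4S,5S,8R,9S,10S,13R)-8-acetoxy-9,13-epoxy-16,19-dihydroxylabd-14-yn-7-one | CC(=O)O[C@@]1(C)C(=O)C[C@H]2[C@@](C)(CO)CCC[C@]2(C)[C@@]12CC[C@@](C#C)(CO)O2 | intermediate
34 | (4S,5S,8R,9S,10S,13R)-8-acetoxy-9,13:15,16-diepoxy-19-hydroxylabd-14-en-7-one (CNP0239339.1) | CC(=O)O[C@@]1(C)C(=O)C[C@H]2[C@@](C)(CO)CCC[C@]2(C)[C@@]12CC[C@]1(C=COC1)O2 | target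

**Summary**

Total step count: 20. Longest linear sequence: 14 steps (steps 1–6, then 13–20); the branch from 12 (steps 7, 8, 10–12, with 18 from step 9) joins at step 13.

Steps most likely to fail:

Step 15 (key step). The activated oxirane may rearrange by hydride shift before the alkene engages, or the C10 cation may lose a proton or be trapped on oxygen so that the cascade stalls after ring A. Poor axial/equatorial discrimination at C4 is a further risk. The fallback closes the two rings one after the other; it sets out from 25 and comes back at 27. SnCl4 in CH2Cl2 at −78 °C should effect the epoxide–olefin monocyclisation of 25 with chloride capture at C10, giving the monocyclic chloro alcohol 1-[(5R)-5-({[tert-butyl(dimethyl)silyl]oxy}methyl)-5-{[tri(propan-2-yl)silyl]ethynyl}-4,5-dihydrofuran-2-yl]-3-[(1S,2S)-6-chloro-2-(hydroxymethyl)-2,6-dimethylcyclohexyl]propan-1-one F1. Et3SiCl/imidazole then gives its C19 triethylsilyl ether F2. RhCl(PPh3)3/Et3SiH converts the enone into the (E)-enol triethylsilyl ether F3. AgOTf with 2,6-di-tert-butyl-4-methylpyridine in CH2Cl2 ionises the tertiary chloride, and the C10 cation alkylates C9 of the enol silane (tert-alkylation of a silyl enol ether) to give 27.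

Step 14. 1,2-Hydrosilylation, or hydride delivery through the s-trans enone, would give an allyl silyl ether or the (Z)-enol ether; the latter would invert C9 in step 15. The fallback sets out from 25 and comes back at 26. Conjugate reduction of 25 with [(Ph3P)CuH]6 in wet benzene should give the saturated 2-acyloxolane (4E)-1-[(5R)-5-({[tert-butyl(dimethyl)silyl]oxy}methyl)-5-{[tri(propan-2-yl)silyl]ethynyl}oxolan-2-yl]-5-methyl-8-[(2S)-2-methyloxiran-2-yl]oct-4-en-1-one F4 as both C9 epimers. Soft enolisation with Et3SiOTf/Et3N in CH2Cl2 should then remove the doubly activated C9–H of either epimer and give the less strained (E)-enol silyl ether 26.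

Step 18. The addition of methyllithium to the flattened, cross-conjugated enone may suffer from poor facial selectivity, attack at silicon or deprotonation. The fallback performs the addition on a saturated chair ketone; it sets out from 27 and comes back at 32. Rubottom oxidation of 27 (LiN(iPr)2, Me3SiCl; then m-CPBA; mild acid) should give the 7-hydroxy ketone (4S,5S,9S,10S,13R)-16-{[tert-butyl(dimethyl)silyl]oxy}-9,13-epoxy-7-hydroxy-19-[(triethylsilyl)oxy]-15-[tri(propan-2-yl)silyl]-17-norlabd-14-yn-8-one F5. MeLi/CeCl3 should then attack C8 equatorially from the α-face, as enforced by the syn-axial C10 methyl group, to give the diol (4S,5S,8S,9S,10S,13R)-16-{[tert-butyl(dimethyl)silyl]oxy}-9,13-epoxy-19-[(triethylsilyl)oxy]-15-[tri(propan-2-yl)silyl]labd-14-yne-7,8-diol F6. Dess–Martin oxidation of the secondary C7 alcohol gives the α-ketol (4S,5S,8R,9S,10S,13R)-16-{[tert-butyl(dimethyl)silyl]oxy}-9,13-epoxy-8-hydroxy-19-[(triethylsilyl)oxy]-15-[tri(propan-2-yl)silyl]labd-14-yn-7-one F7, and acetylation of its tertiary alcohol (Ac2O, DMAP, Et3N) gives 32.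

Further compounds
F1 | step 15 | 1-[(5R)-5-({[tert-butyl(dimethyl)silyl]oxy}methyl)-5-{[tri(propan-2-yl)silyl]ethynyl}-4,5-dihydrofuran-2-yl]-3-[(1S,2S)-6-chloro-2-(hydroxymethyl)-2,6-dimethylcyclohexyl]propan-1-one | CC1(Cl)CCC[C@](C)(CO)[C@@H]1CCC(=O)C2=CC[C@@](C#C[Si](C(C)C)(C(C)C)C(C)C)(CO[Si](C)(C)C(C)(C)C)O2
F2 | step 15 | 1-[(5R)-5-({[tert-butyl(dimethyl)silyl]oxy}methyl)-5-{[tri(propan-2-yl)silyl]ethynyl}-4,5-dihydrofuran-2-yl]-3-[(1S,2S)-6-chloro-2,6-dimethyl-2-{[(triethylsilyl)oxy]methyl}cyclohexyl]propan-1-one | CC1(Cl)CCC[C@](C)(CO[Si](CC)(CC)CC)[C@@H]1CCC(=O)C2=CC[C@@](C#C[Si](C(C)C)(C(C)C)C(C)C)(CO[Si](C)(C)C(C)(C)C)O2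
F3 | step 15 | tert-butyl{[(2R,5E)-5-{3-[(1S,2S)-6-chloro-2,6-dimethyl-2-{[(triethylsilyl)oxy]methyl}cyclohexyl]-1-[(triethylsilyl)oxy]propylidene}-2-{[tri(propan-2-yl)silyl]ethynyl}oxolan-2-yl]methoxy}dimethylsilane | CC1(Cl)CCC[C@](C)(CO[Si](CC)(CC)CC)[C@@H]1CC/C(O[Si](CC)(CC)CC)=C2/CC[C@@](C#C[Si](C(C)C)(C(C)C)C(C)C)(CO[Si](C)(C)C(C)(C)C)O2
F4 | step 14 | (4E)-1-[(5R)-5-({[tert-butyl(dimethyl)silyl]oxy}methyl)-5-{[tri(propan-2-yl)silyl]ethynyl}oxolan-2-yl]-5-methyl-8-[(2S)-2-methyloxiran-2-yl]oct-4-en-1-one | C[C@@]1(CO1)CCC/C(C)=C/CCC(=O)C2CC[C@@](C#C[Si](C(C)C)(C(C)C)C(C)C)(CO[Si](C)(C)C(C)(C)C)O2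
F5 | step 18 | (4S,5S,9S,10S,13R)-16-{[tert-butyl(dimethyl)silyl]oxy}-9,13-epoxy-7-hydroxy-19-[(triethylsilyl)oxy]-15-[tri(propan-2-yl)silyl]-17-norlabd-14-yn-8-one | O=C1C(O)C[C@H]2[C@@](C)(CO[Si](CC)(CC)CC)CCC[C@]2(C)[C@@]12CC[C@@](C#C[Si](C(C)C)(C(C)C)C(C)C)(CO[Si](C)(C)C(C)(C)C)O2
F6 | step 18 | (4S,5S,8S,9S,10S,13R)-16-{[tert-butyl(dimethyl)silyl]oxy}-9,13-epoxy-19-[(triethylsilyl)oxy]-15-[tri(propan-2-yl)silyl]labd-14-yne-7,8-diol | O[C@@]1(C)C(O)C[C@H]2[C@@](C)(CO[Si](CC)(CC)CC)CCC[C@]2(C)[C@@]12CC[C@@](C#C[Si](C(C)C)(C(C)C)C(C)C)(CO[Si](C)(C)C(C)(C)C)O2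
F7 | step 18 | (4S,5S,8R,9S,10S,13R)-16-{[tert-butyl(dimethyl)silyl]oxy}-9,13-epoxy-8-hydroxy-19-[(triethylsilyl)oxy]-15-[tri(propan-2-yl)silyl]labd-14-yn-7-one | O[C@@]1(C)C(=O)C[C@H]2[C@@](C)(CO[Si](CC)(CC)CC)CCC[C@]2(C)[C@@]12CC[C@@](C#C[Si](C(C)C)(C(C)C)C(C)C)(CO[Si](C)(C)C(C)(C)C)O2
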